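**Retrosynthetic overview**
- The target is taken back to kaempferol by sulfation of the 3-, 7- and 4'-hydroxyls (the chelated 5-OH stays free), and kaempferol to its 5,7,4'-tribenzyl ether by hydrogenolysis.
- The benzylated flavonol comes from a flavan-3,4-diol by double oxidation and enolisation, and the diol from syn-dihydroxylation of the C3=C4 bond of a 2-aryl-2H-chromene.
- The 2H-chromene comes from an aryl 1-arylpropargyl ether by a thermal propargyl Claisen shift, hydrogen shift and oxa-electrocyclization, which makes C4–C4a and O1–C2 and closes ring C onto purchased rings A and B.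
- The strategy rests on this feature: ring C is fused to ring A through O1–C8a and C4–C4a on neighbouring carbons of a phenol ring whose 5- and 7-oxygens make both ortho carbons equivalent, C2 carries ring B, and the C3=C4 alkene is the latent 3-OH/4-C=O.
- The ether comes from Mitsunobu coupling of 3,5-bis(benzyloxy)phenol with the propargylic alcohol made from 4-(benzyloxy)benzaldehyde and ethynylmagnesium bromide.

Key step: step 3

Assumption: the target is drawn as the free tris(hydrogen sulfate); the sulfation should deliver an ammonium salt, which is converted into the acid form by brief passage through a cold H+-form cation-exchange resin (the salt is the form to store). The target has no stereocentre; the stereocentres of compounds 3 to 12 are transient and are carried racemic.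

**Step 1**
Reactants: 1 4-(benzyloxy)benzaldehyde; 2 ethynylmagnesium bromide
Product: 3 racemic 1-[4-(benzyloxy)phenyl]prop-2-yn-1-ol
Conditions: HC≡CMgBr (1.3 equiv), THF, 0 °C to rt; sat. aq NH4Cl
Reagents that add atoms: none
Why: Grignard 1,2-addition of an alkynyl nucleophile to a non-enolisable aryl aldehyde; the carbinol centre forms racemic, which is acceptable because this carbon (future C2) ends as an sp2 carbon.

**Step 2**
Reactants: 3 racemic 1-[4-(benzyloxy)phenyl]prop-2-yn-1-ol; 4 3,5-bis(benzyloxy)phenol
Product: 5 racemic 1,3-bis(benzyloxy)-5-({1-[4-(benzyloxy)phenyl]prop-2-yn-1-yl}oxy)benzene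
Conditions: PPh3, DIAD (slow addition), THF, 0 °C to rt
Reagents that add atoms: none
Why: Mitsunobu etherification, in which the phenol is acidic enough to protonate the betaine and its phenoxide displaces the oxyphosphonium group of the secondary propargylic alcohol; the configuration is irrelevant because 3 is racemic.

**Step 3**
Reactants: 5 racemic 1,3-bis(benzyloxy)-5-({1-[4-(benzyloxy)phenyl]prop-2-yn-1-yl}oxy)benzene
Product: 9 racemic 5,7-bis(benzyloxy)-2-[4-(benzyloxy)phenyl]-2H-chromene, via allenyl cyclohexadienone 6 (not isolated), via ortho-allenylphenol 7 (not isolated), via ortho-quinone methide 8 (not isolated)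
Conditions: PhNEt2 (degassed, 0.05 M), Ar, 160–180 °C; solvent removed in vacuo, chromatography on Et3N-deactivated silica
Reagents that add atoms: none
Why: Heating triggers an aromatic propargyl Claisen [3,3] shift in which the ether O–C bond (the later O1–C2) breaks and the alkyne terminus (future C4) bonds to the ortho ring carbon (C4a), giving allenyl dienone 6, which enolises to allenylphenol 7. A [1,5]-hydrogen shift from the phenolic O–H to the central allene carbon (future C3) gives ortho-quinone methide 8 with a Z exocyclic alkene, so that the carbonyl oxygen and the styryl terminus face each other. A thermal disrotatory six-electron oxa-electrocyclization then re-forms O1–C2 and closes ring C as the six-membered 2H-pyran while ring A regains aromaticity. The closest known reaction type is the thermal rearrangement of aryl propargyl ethers to 2H-chromenes in N,N-dialkylaniline solvents, here helped by the aryl group on the propargylic carbon. The only new stereocentre, C2, has no controlling element and forms racemic, which is harmless because C2 becomes sp2 in step 5. The step needs ortho regioselectivity and pyran rather than furan closure: the mirror symmetry of the 3,5-bis(benzyloxy)phenoxy ring makes its two free ortho carbons identical, and a weakly basic, non-ionising medium without fluoride or strong base disfavours the benzofuran and ion-pair pathways.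

**Step 4**
Reactants: 9 racemic 5,7-bis(benzyloxy)-2-[4-(benzyloxy)phenyl]-2H-chromene
Product: 10 rac-(2R,3S,4S)-5,7-bis(benzyloxy)-2-[4-(benzyloxy)phenyl]-3,4-dihydro-2H-chromene-3,4-diol (2,3-trans-3,4-cis: both hydroxyls cis to each other and trans to the C2 aryl group)
Conditions: OsO4 (cat.), NMO, acetone/H2O, rt; aq Na2SO3
Reagents that add atoms: osmium tetroxide OsO4, O=[Os](=O)(=O)=O; N-methylmorpholine N-oxide, C[N+]1([O-])CCOCC1; water, O
Why: Catalytic OsO4/NMO syn-dihydroxylation of the electron-rich styrenic C3=C4 bond, with the osmium reagent adding to the face opposite the C2 aryl group so that C3 and C4 are set relative to C2; all three centres are erased in step 5, so imperfect facial selectivity does no harm.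

**Step 5**
Reactants: 10 rac-(2R,3S,4S)-5,7-bis(benzyloxy)-2-[4-(benzyloxy)phenyl]-3,4-dihydro-2H-chromene-3,4-diol
Product: 13 5,7-bis(benzyloxy)-2-[4-(benzyloxy)phenyl]-3-hydroxy-4H-chromen-4-one, via trans-dihydroflavonol 11 (not isolated), via chromane-3,4-dione 12 (not isolated)
Conditions: IBX (4 equiv), DMSO, rt to 50 °C
Reagents that add atoms: none
Why: IBX oxidation of a 1,2-diol to the 1,2-dicarbonyl without C–C cleavage, the benzylic C4 alcohol going first to 11 and the ketol then to dione 12, whose doubly activated C2–H enolises to the aromatic 3-hydroxy-4-pyranone; any direct IBX dehydrogenation of 11 leads to the same flavonol.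

**Step 6**
Reactants: 13 5,7-bis(benzyloxy)-2-[4-(benzyloxy)phenyl]-3-hydroxy-4H-chromen-4-one
Product: 14 kaempferol (3,5,7-trihydroxy-2-(4-hydroxyphenyl)-4H-chromen-4-one)
Conditions: H2 (1 atm), 10% Pd/C, THF/MeOH, rt
Reagents that add atoms: none
Why: Catalytic hydrogenolysis of three aryl benzyl ethers, under which the aromatic pyranone C2=C3 bond and the carbonyl are not reduced at ambient pressure and temperature.

**Step 7**
Reactants: 14 kaempferol
Product: 15 kaempferol 3,7,4'-tri-O-sulfate
Conditions: SO3·NMe3 (5 equiv, HPLC control), Et3N, DMA, 60 °C; then sulfonic acid cation-exchange resin (H+ form), H2O, 0 °C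
Reagents that add atoms: sulfur trioxide–trimethylamine complex SO3·NMe3, C[N+](C)(C)S(=O)(=O)[O-]
Why: O-sulfation of phenols by an amine–sulfur trioxide complex, in which the acidic, unhindered 7- and 4'-hydroxyls react first and the enolic 3-hydroxyl next, while the 5-hydroxyl is peri-hindered and locked in a strong hydrogen bond to the C4 carbonyl and should stay free under stoichiometric control.

**Compound list**
1 | 4-(benzyloxy)benzaldehyde | O=Cc1ccc(OCc2ccccc2)cc1 | starting material
2 | ethynylmagnesium bromide | C#C[Mg]Br | starting material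
3 | racemic 1-[4-(benzyloxy)phenyl]prop-2-yn-1-ol | C#CC(O)c1ccc(OCc2ccccc2)cc1 | intermediate
4 | 3,5-bis(benzyloxy)phenol | Oc1cc(OCc2ccccc2)cc(OCc2ccccc2)c1 | starting material
5 | racemic 1,3-bis(benzyloxy)-5-({1-[4-(benzyloxy)phenyl]prop-2-yn-1-yl}oxy)benzene | C#CC(Oc1cc(OCc2ccccc2)cc(OCc2ccccc2)c1)c1ccc(OCc2ccccc2)cc1 | intermediate
6 | 3,5-bis(benzyloxy)-6-{3-[4-(benzyloxy)phenyl]propa-1,2-dien-1-yl}cyclohexa-2,4-dien-1-one (stereoisomer mixture, not isolated) | O=C1C=C(OCc2ccccc2)C=C(OCc2ccccc2)C1C=C=Cc1ccc(OCc2ccccc2)cc1 | intermediate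
7 | 3,5-bis(benzyloxy)-2-{3-[4-(benzyloxy)phenyl]propa-1,2-dien-1-yl}phenol (racemic allene, not isolated) | Oc1cc(OCc2ccccc2)cc(OCc2ccccc2)c1C=C=Cc1ccc(OCc2ccccc2)cc1 | intermediate
8 | (6Z)-3,5-bis(benzyloxy)-6-{3-[4-(benzyloxy)phenyl]prop-2-en-1-ylidene}cyclohexa-2,4-dien-1-one (styryl alkene geometry undefined, not isolated) | O=C1C=C(OCc2ccccc2)C=C(OCc2ccccc2)/C1=C/C=Cc1ccc(OCc2ccccc2)cc1 | intermediate
9 | racemic 5,7-bis(benzyloxy)-2-[4-(benzyloxy)phenyl]-2H-chromene | C1(c2ccc(OCc3ccccc3)cc2)Oc2cc(OCc3ccccc3)cc(OCc3ccccc3)c2C=C1 | intermediate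
10 | rac-(2R,3S,4S)-5,7-bis(benzyloxy)-2-[4-(benzyloxy)phenyl]-3,4-dihydro-2H-chromene-3,4-diol (one enantiomer of the racemate drawn) | O[C@H]1c2c(OCc3ccccc3)cc(OCc3ccccc3)cc2O[C@H](c2ccc(OCc3ccccc3)cc2)[C@H]1O | intermediate
11 | rac-(2R,3R)-5,7-bis(benzyloxy)-2-[4-(benzyloxy)phenyl]-3-hydroxy-2,3-dihydro-4H-chromen-4-one (one enantiomer drawn, not isolated) | O=C1c2c(OCc3ccccc3)cc(OCc3ccccc3)cc2O[C@H](c2ccc(OCc3ccccc3)cc2)[C@H]1O | intermediate
12 | racemic 5,7-bis(benzyloxy)-2-[4-(benzyloxy)phenyl]-2H-chromene-3,4-dione (not isolated) | O=C1C(=O)c2c(OCc3ccccc3)cc(OCc3ccccc3)cc2OC1c1ccc(OCc2ccccc2)cc1 | intermediate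
13 | 5,7-bis(benzyloxy)-2-[4-(benzyloxy)phenyl]-3-hydroxy-4H-chromen-4-one | O=c1c(O)c(-c2ccc(OCc3ccccc3)cc2)oc2cc(OCc3ccccc3)cc(OCc3ccccc3)c12 | intermediate
14 | kaempferol | O=c1c(O)c(-c2ccc(O)cc2)oc2cc(O)cc(O)c12 | intermediate
15 | kaempferol 3,7,4'-tri-O-sulfate | O=c1c(OS(=O)(=O)O)c(-c2ccc(OS(=O)(=O)O)cc2)oc2cc(OS(=O)(=O)O)cc(O)c12 | target

**Step count**
Total steps: 7. Longest linear sequence: 7 steps (from 1 to 15; phenol 4 enters at step 2).

**Steps most likely to fail**

1. Step 3. The doubly activated propargylic C–O bond may ionise to an ion pair instead of rearranging, which would lead to C-propargylation and 4-aryl-4H-chromene or benzofuran formation. Prolonged heating may also isomerise or oligomerise the acid-sensitive 2H-chromene. The fallback sets out from aldehyde 1 and bypasses steps 1 and 2. Claisen–Schmidt condensation of 1 with 1-[2,4-bis(benzyloxy)-6-hydroxyphenyl]ethan-1-one F1 (KOH, EtOH, rt) should give the chalcone (E)-1-[2,4-bis(benzyloxy)-6-hydroxyphenyl]-3-[4-(benzyloxy)phenyl]prop-2-en-1-one F2. Carbonyl reduction with NaBH4 in i-PrOH/THF should give the allylic alcohol racemic (E)-3,5-bis(benzyloxy)-2-{3-[4-(benzyloxy)phenyl]-1-hydroxyprop-2-en-1-yl}phenol F3. On warming with a little AcOH, F3 should lose water to the ortho-quinone methide 8 and close to the chromene; the fallback comes back to the route at compound 9.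

2. Step 2. The oxyphosphonium intermediate of the electron-rich benzylic propargylic alcohol may ionise, so that the phenol is alkylated at carbon, attacked in the SN2' sense to an allenyl ether, or the alcohol is lost by elimination. The fallback sets out from alcohol 3. Acetylation (Ac2O, pyridine, DMAP) should give racemic 1-[4-(benzyloxy)phenyl]prop-2-yn-1-yl acetate F4. Copper-catalysed propargylic etherification with phenol 4 (Cu(MeCN)4PF6, monovalent copper, with a 2,6-bis(oxazolin-2-yl)pyridine ligand, i-Pr2NEt, MeOH, 0 °C) should proceed through a copper allenylidene that the phenoxide attacks at the propargylic carbon; the fallback comes back to the route at compound 5.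

3. Step 7. Sulfation may stop short at the hydrogen-bonded 3-hydroxyl, run on to O5 under forcing, or lose sulfate by hydrolysis while the polar acid form is isolated, and the partly sulfated products are hard to separate. The fallback sets out from kaempferol 14. Reaction with 2,2,2-trichloroethyl chlorosulfate (ClSO2OCH2CCl3, 3.3 equiv), Et3N and DMAP in THF at 0 °C should give the neutral, chromatographable kaempferol 3,7,4'-tris(2,2,2-trichloroethyl sulfate) F5. Reductive removal of the trichloroethyl groups (Zn dust, HCO2NH4, MeOH, rt) followed by H+-form ion exchange should deliver the trisulfate; the fallback comes back to the route at compound 15.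

**Further compounds**
F1 | step 3 | 1-[2,4-bis(benzyloxy)-6-hydroxyphenyl]ethan-1-one | CC(=O)c1c(O)cc(OCc2ccccc2)cc1OCc1ccccc1
F2 | step 3 | (E)-1-[2,4-bis(benzyloxy)-6-hydroxyphenyl]-3-[4-(benzyloxy)phenyl]prop-2-en-1-one | O=C(/C=C/c1ccc(OCc2ccccc2)cc1)c1c(O)cc(OCc2ccccc2)cc1OCc1ccccc1
F3 | step 3 | racemic (E)-3,5-bis(benzyloxy)-2-{3-[4-(benzyloxy)phenyl]-1-hydroxyprop-2-en-1-yl}phenol | OC(/C=C/c1ccc(OCc2ccccc2)cc1)c1c(O)cc(OCc2ccccc2)cc1OCc1ccccc1
F4 | step 2 | racemic 1-[4-(benzyloxy)phenyl]prop-2-yn-1-yl acetate | C#CC(OC(C)=O)c1ccc(OCc2ccccc2)cc1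
F5 | step 7 | kaempferol 3,7,4'-tris(2,2,2-trichloroethyl sulfate) | O=c1c(OS(=O)(=O)OCC(Cl)(Cl)Cl)c(-c2ccc(OS(=O)(=O)OCC(Cl)(Cl)Cl)cc2)oc2cc(OS(=O)(=O)OCC(Cl)(Cl)Cl)cc(O)c12
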